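**Retrosynthetic overview**
1. 15 ⇐ 14 (acetylation) ⇐ 13 (hydride to the α-face of the C6 ketone) ⇐ 12 (oxidation). C6 is fixed last, on the closed trans-decalin.
2. Ring B (C5–C6–C7–C8–C9–C10) of 12 ⇐ monocarbocyclic aldehyde 11. The C6–C7 bond is made by a photochemical Norrish type 2 / vinylogous Yang closure.
3. Enabling feature: in ring B, C6(O)–C7H2–C8(CH3)=C9 is a homoallylic alcohol, and C9 lies γ to C6 along C6–C5–C10–C9. In the open form, C9–H is therefore both the γ-hydrogen of the C6 aldehyde and allylic to C7=C8, so hydrogen transfer followed by C6–C7 coupling gives the carbinol and the tetrasubstituted alkene together.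
4. 11 ⇐ (S)-dienol 9 by anionic oxy-Cope rearrangement (C9–C10 made, chirality passed from C6 to C10). 9 ⇐ 1 + 2 + AlMe3 + 4 + 7.
5. Ring order: ring A (present in 1), butenolide (present in 7, attached in step 3), ring B last (step 5).

Key step: step 5

Atom numbers follow labdane numbering. Ring A is C1–C5 and C10. Ring B is C5–C10. C11–C12 is the ethylene link and C13–C16 the butenolide. C17 is the methyl on C8, C18/C19 are on C4, and C20 is on C10.
Assumption: the (S)-configured phosphoric acid is taken to give the (S)-carbinol, as it does for aryl and alkenyl aldehydes; if the hindered enal responds in the opposite sense, the (R)-acid is used.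

**Step 1**
Reactants: 1 β-cyclocitral; 2 allenylboronic acid pinacol ester
Product: 3 (1S)-1-(2,6,6-trimethylcyclohex-1-en-1-yl)but-3-yn-1-ol
Conditions: (S)-3,3'-bis(2,4,6-triisopropylphenyl)-1,1'-binaphthyl-2,2'-diyl hydrogen phosphate ((S)-TRIP, 10 mol %), 4 Å molecular sieves, toluene, −20 to 0 °C; aq. NaHCO3
Reagents that add atoms: none
Why: Brønsted-acid-catalysed asymmetric propargylation (allenylboration) runs through a closed six-membered SE2' transition state in which the chiral phosphoric acid binds a boronate oxygen and the formyl hydrogen, so that only 1,2-addition occurs, the terminal alkyne results, and one aldehyde face is attacked to set C6 as (S).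

**Step 2**
Reactants: 3 (1S)-1-(2,6,6-trimethylcyclohex-1-en-1-yl)but-3-yn-1-ol; 4 vinyl bromide
Product: 6 (1S,3E)-3-methyl-1-(2,6,6-trimethylcyclohex-1-en-1-yl)hexa-3,5-dien-1-ol, via alkenylalane 5 (not isolated)
Conditions: AlMe3 (3.5 equiv), Cp2ZrCl2 (0.3 equiv), CH2Cl2, 0 to 23 °C; then 4, Pd(PPh3)4 (5 mol %), ZnCl2 (0.5 equiv), THF, 23 °C; aq. Rochelle salt
Reagents that add atoms: trimethylaluminium, C[Al](C)C
Why: Zirconium-catalysed carboalumination adds CH3 and aluminium syn across the terminal alkyne, CH3 going to the inner carbon C8, and the palladium-catalysed Negishi-type coupling of alkenylalane 5 proceeds by retention, which fixes the (E)-trisubstituted C8=C9 alkene needed for the later pericyclic step while C6, masked as its aluminium alkoxide, is untouched.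

**Step 3**
Reactants: 6 (1S,3E)-3-methyl-1-(2,6,6-trimethylcyclohex-1-en-1-yl)hexa-3,5-dien-1-ol; 7 4-bromofuran-2(5H)-one
Product: 9 4-[(3E,6S)-6-hydroxy-4-methyl-6-(2,6,6-trimethylcyclohex-1-en-1-yl)hex-3-en-1-yl]furan-2(5H)-one, via alkylborane 8 (not isolated)
Conditions: 9-BBN-H (2.3 equiv), THF, 0 to 23 °C; then 7, PdCl2(dppf) (5 mol %), AsPh3 (10 mol %), Cs2CO3 (2 equiv), DMF/H2O, 23 °C
Reagents that add atoms: none
Why: 9-BBN-H adds only to the monosubstituted end of the diene (boron on C12), leaving the tri- and tetrasubstituted alkenes alone, and the B-alkyl Suzuki–Miyaura coupling of 8 joins C12 to the β-carbon of the ready-made butenolide under mild carbonate conditions, no stereocentre being formed.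

**Step 4**
Reactants: 9 4-[(3E,6S)-6-hydroxy-4-methyl-6-(2,6,6-trimethylcyclohex-1-en-1-yl)hex-3-en-1-yl]furan-2(5H)-one
Product: 11 (1S,2R)-2,6,6-trimethyl-2-[(3S)-2-methyl-5-(5-oxo-2,5-dihydrofuran-3-yl)pent-1-en-3-yl]cyclohexane-1-carbaldehyde (formyl group and C9 chain trans), via dipotassium enolate 10 (not isolated)
Conditions: KN(SiMe3)2 (2.5 equiv), 18-crown-6 (2.5 equiv), THF, −78 to 23 °C; cannulated into AcOH/THF, −78 °C; Et3N (0.1 equiv), CH2Cl2, 0 °C
Reagents that add atoms: none
Why: Anionic oxy-Cope rearrangement through a chair in which the alkoxide is equatorial, because an axial oxygen would collide with the C20 methyl that stands cis to C6 on the tetrasubstituted alkene, trades the (S)-carbinol for the quaternary C10 (and C9), while the second equivalent of base only parks the butenolide as its furanolate, and kinetic protonation of the exocyclic enolate from the face opposite the axial methyl groups on C4 and C10 sets C5–H trans to the C10 methyl.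

**Step 5**
Reactants: 11 (1S,2R)-2,6,6-trimethyl-2-[(3S)-2-methyl-5-(5-oxo-2,5-dihydrofuran-3-yl)pent-1-en-3-yl]cyclohexane-1-carbaldehyde
Product: 12 4-{2-[(4S,4aS,8aS)-4-hydroxy-2,5,5,8a-tetramethyl-3,4,4a,5,6,7,8,8a-octahydronaphthalen-1-yl]ethyl}furan-2(5H)-one (6α-alcohol, 5α-H, 10β-methyl)
Conditions: hν (300 nm lamps, Pyrex), benzene/t-BuOH 4:1 (5 mM), argon, 20 °C
Reagents that add atoms: none
Why: Proposed new method: n→π* excitation of the aldehyde is followed by 1,5-hydrogen transfer through the six-membered array O=C6–C5–C10–C9–H, which gives a hydroxy biradical whose carbon radical is delocalised from C9 to C7, and coupling of C6 to C7 then delivers the cyclohexenol, an isomer of 11. The closest known reaction type is the Norrish type 2 / Yang photocyclisation of δ,ε-unsaturated ketones of the hept-6-en-2-one kind, where the allylic biradical closes at its far end to cyclohex-3-enols beside vinylcyclobutanols; it has not been used on such an aldehyde or to close a decalin ring. Ring B is closed by 1,6 radical–radical recombination (C6–C7 bond, six-membered, new C8=C9 bond endocyclic), and no other ring is formed. The only new stereocentre, C6, should be set by a half-chair closure that keeps the hydroxyl equatorial (α), away from the axial methyl groups on C4 and C10, and it is re-set in steps 6 and 7, whereas C5 and C10 are untouched and C9 becomes planar. The step needs three things: abstraction at C9 only, 1,6- over 1,4-closure, and closure over cleavage of C5–C10; the first is secured by the weak tertiary allylic C9–H compared with the methyl and methylene γ-hydrogens, the second by the trans placement of formyl and C9 (a trans-fused cyclobutanol carrying two adjacent fully substituted carbons is strained) together with allylic strain that holds C10 cis to C7 in the allyl radical, and the third is helped by t-BuOH, which hydrogen-bonds the hydroxy biradical and slows back transfer. Light of 300 nm is absorbed by the aldehyde alone, since the butenolide absorbs only at shorter wavelength.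

**Step 6**
Reactants: 12 4-{2-[(4S,4aS,8aS)-4-hydroxy-2,5,5,8a-tetramethyl-3,4,4a,5,6,7,8,8a-octahydronaphthalen-1-yl]ethyl}furan-2(5H)-one
Product: 13 4-{2-[(4aS,8aS)-2,5,5,8a-tetramethyl-4-oxo-3,4,4a,5,6,7,8,8a-octahydronaphthalen-1-yl]ethyl}furan-2(5H)-one
Conditions: Dess–Martin periodinane (1.3 equiv), NaHCO3 (5 equiv), CH2Cl2, 0 °C
Reagents that add atoms: none
Why: Dess–Martin oxidation under bicarbonate buffer is neutral enough to give the β,γ-unsaturated ketone without moving the C8=C9 bond into conjugation or epimerising C5, and it merges both possible C6 epimers of 12 into one compound.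

**Step 7**
Reactants: 13 4-{2-[(4aS,8aS)-2,5,5,8a-tetramethyl-4-oxo-3,4,4a,5,6,7,8,8a-octahydronaphthalen-1-yl]ethyl}furan-2(5H)-one
Product: 14 4-{2-[(4R,4aS,8aS)-4-hydroxy-2,5,5,8a-tetramethyl-3,4,4a,5,6,7,8,8a-octahydronaphthalen-1-yl]ethyl}furan-2(5H)-one (6β-alcohol)
Conditions: NaBH4 (1.5 equiv), CeCl3·7H2O (1.2 equiv), MeOH/CH2Cl2, −78 to −20 °C
Reagents that add atoms: none
Why: Luche reduction is fast, weakly acidic and selective for the ketone over the butenolide, and hydride can reach C6 only from the α-face because the β-face is closed by the axial methyl groups on C4 and C10, which sets the axial 6β-alcohol, (R) at C6.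

**Step 8**
Reactants: 14 4-{2-[(4R,4aS,8aS)-4-hydroxy-2,5,5,8a-tetramethyl-3,4,4a,5,6,7,8,8a-octahydronaphthalen-1-yl]ethyl}furan-2(5H)-one
Product: 15 (1R,4aS,8aS)-3,4a,8,8-tetramethyl-4-[2-(5-oxo-2,5-dihydrofuran-3-yl)ethyl]-1,2,4a,5,6,7,8,8a-octahydronaphthalen-1-yl acetate (target)
Conditions: Ac2O (3 equiv), DMAP (0.2 equiv), Et3N (4 equiv), CH2Cl2, 23 to 40 °C
Reagents that add atoms: acetic anhydride, CC(=O)OC(C)=O
Why: DMAP-catalysed acyl transfer esterifies the hindered axial alcohol by retention at C6 and touches neither the tetrasubstituted alkene nor the lactone.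

**Compound list**
1 | β-cyclocitral (2,6,6-trimethylcyclohex-1-ene-1-carbaldehyde) | CC1=C(C=O)C(C)(C)CCC1 | starting material
2 | allenylboronic acid pinacol ester | C=C=CB1OC(C)(C)C(C)(C)O1 | starting material
3 | (1S)-1-(2,6,6-trimethylcyclohex-1-en-1-yl)but-3-yn-1-ol | O[C@@H](CC#C)C1=C(C)CCCC1(C)C | intermediate
4 | vinyl bromide | C=CBr | starting material
5 | (E)-alkenyl(dimethyl)alane, hydroxyl as dimethylaluminium alkoxide | C[Al](C)O[C@@H](C/C(C)=C/[Al](C)C)C1=C(C)CCCC1(C)C | intermediate
6 | (1S,3E)-3-methyl-1-(2,6,6-trimethylcyclohex-1-en-1-yl)hexa-3,5-dien-1-ol | O[C@@H](C/C(C)=C/C=C)C1=C(C)CCCC1(C)C | intermediate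
7 | 4-bromofuran-2(5H)-one | O=C1C=C(Br)CO1 | starting material
8 | C12 B-alkyl-9-BBN, hydroxyl as 9-BBN borinate | B1(C2CCCC1CCC2)O[C@@H](C/C(C)=C/CCB3C4CCCC3CCC4)C5=C(C)CCCC5(C)C | intermediate
9 | 4-[(3E,6S)-6-hydroxy-4-methyl-6-(2,6,6-trimethylcyclohex-1-en-1-yl)hex-3-en-1-yl]furan-2(5H)-one | O[C@@H](C/C(C)=C/CCC1=CC(=O)OC1)C2=C(C)CCCC2(C)C | intermediate
10 | dipotassium salt: aldehyde enolate and furan-2-olate | [K+].[K+].[O-]/C=C1\C(C)(C)CCC[C@]1(C)[C@@H](CCc2coc([O-])c2)C(C)=C | intermediate
11 | (1S,2R)-2,6,6-trimethyl-2-[(3S)-2-methyl-5-(5-oxo-2,5-dihydrofuran-3-yl)pent-1-en-3-yl]cyclohexane-1-carbaldehyde | O=C[C@H]1C(C)(C)CCC[C@]1(C)[C@@H](CCC2=CC(=O)OC2)C(C)=C | intermediate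
12 | 6α-alcohol, (4S,4aS,8aS) | O[C@H]1CC(C)=C(CCC2=CC(=O)OC2)[C@@]2(C)CCCC(C)(C)[C@H]12 | intermediate
13 | 6-ketone, (4aS,8aS) | O=C1CC(C)=C(CCC2=CC(=O)OC2)[C@@]2(C)CCCC(C)(C)[C@H]12 | intermediate
14 | 6β-alcohol, (4R,4aS,8aS) | O[C@@H]1CC(C)=C(CCC2=CC(=O)OC2)[C@@]2(C)CCCC(C)(C)[C@H]12 | intermediate
15 | CNP0128495.1, 6β-acetate | CC(=O)O[C@@H]1CC(C)=C(CCC2=CC(=O)OC2)[C@@]2(C)CCCC(C)(C)[C@H]12 | target

**Total step count:** 8. **Longest linear sequence:** 8 (1 → 15).

**Steps most likely to fail**

Step 5. The excited aldehyde may lose its energy in several other ways: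
- α-cleavage and decarbonylation;
- oxetane formation with the neighbouring 1,1-disubstituted alkene;
- fragmentation of the biradical across C5–C10;
- return of hydrogen to C7.

The fallback uses known chemistry, sets out from 11 and comes back at 14. Me2AlCl in CH2Cl2 (−78 to 0 °C) promotes a type 2 carbonyl-ene cyclisation to the 6β-hydroxy exocyclic-methylene decalin F1, whose C6 configuration and alkene position do not matter. Buffered Dess–Martin oxidation gives the β,γ-unsaturated 8(17)-en-6-one F2. Equilibrating enol acetylation (Ac2O, TsOH, warm toluene) collects all alkene isomers in the more substituted 6-acetoxy-6,8-diene F3. NaBH4 in EtOH/THF at 0 °C then carries out the deconjugative reduction known for steroidal dienol acetates: acetate cleavage, protonation at C7, and α-face hydride delivery. This gives 14.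

Step 4. The potassium alkoxide may fragment to 1 and an allyl anion. The chair may lose its facial preference, which erodes the transfer of chirality. The furanolate may also condense during the quench. The fallback sets out from 9 and comes back at 11, replacing the charged rearrangement by a neutral one on a protected substrate. Silylation (Me3SiCl, imidazole, CH2Cl2) gives the trimethylsilyl ether F4. Heating in o-dichlorobenzene in a sealed tube (200–220 °C) brings about the siloxy-Cope rearrangement to the silyl enol ether F5; with the hydroxyl capped, no base is present and no retro-ene cleavage can occur. Aqueous citric acid in THF at 0 °C releases 11 by protonation from the same open α-face.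

Step 1. The aldehyde is flanked by a methyl and a gem-dimethyl group, so it may fit the catalyst pocket badly, giving slow addition and poor facial selectivity. The fallback sets out from 1 and comes back at 3, changing from catalyst control to stoichiometric reagent control. The reagent is the B-allenyl-1,3,2-diazaborolidine made from BBr3, the bis(p-toluenesulfonamide) of enantiopure 1,2-diphenylethane-1,2-diamine and triphenyl(prop-2-yn-1-yl)stannane. It adds to 1 at −78 °C through a closed SE2' transition state, and the enantiomer of the diamine that gives the (S)-alcohol is chosen.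

**Further compounds**
F1 | step 5 | 4-{2-[6β-hydroxy-8(17)-methylene decalin, 5α-H, 9α-H, 10β-methyl]ethyl}furan-2(5H)-one | O[C@@H]1CC(=C)[C@H](CCC2=CC(=O)OC2)[C@@]2(C)CCCC(C)(C)[C@H]12
F2 | step 5 | corresponding 8(17)-en-6-one | O=C1CC(=C)[C@H](CCC2=CC(=O)OC2)[C@@]2(C)CCCC(C)(C)[C@H]12
F3 | step 5 | 6-acetoxy-6,8-diene (dienol acetate) | CC(=O)OC1=CC(C)=C(CCC2=CC(=O)OC2)[C@@]2(C)CCCC(C)(C)[C@H]12
F4 | step 4 | trimethylsilyl ether of 9 | C[Si](C)(C)O[C@@H](C/C(C)=C/CCC1=CC(=O)OC1)C2=C(C)CCCC2(C)C
F5 | step 4 | trimethylsilyl enol ether of 11 | C[Si](C)(C)O/C=C1\C(C)(C)CCC[C@]1(C)[C@@H](CCC2=CC(=O)OC2)C(C)=C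
F0 | step 1 | none | none
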